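Geranyl = (2E)-3,7-dimethylocta-2,6-dien-1-yl; prenyl = 3-methylbut-2-en-1-yl.

## Analysis of the target

Target 32 is an enolised bicyclo[3.3.1]nonane-2,4,9-trione. The atoms are numbered C1 (bridgehead next to the CMe2 carbon C8), C2–C3–C4 (the enolised dicarbonyl arc, 3,4-dihydroxybenzoyl on C3), C5 (second bridgehead), C6 (CH2), C7 (CH–prenyl), C8 and C9 (bridging ketone). Ring A is C1–C2–C3–C4–C5–C9 and ring B is C1–C8–C7–C6–C5–C9. Both bridgeheads are quaternary and carry geranyl groups, so C1, C8 and C5 are three fully substituted ring carbons, two of them adjacent. There are three stereocentres, (1S,5S,7R) in this numbering. C1 and C5 are coupled by the bridge, so the independent elements are the absolute configuration at C7 and the relation C5/C7: the prenyl group is equatorial on chair ring B, cis to the C5 geranyl group and trans to the C4 and C2 arms. Sensitive functions are five trisubstituted alkenes (acid, electrophilic oxidants and π-acids threaten them, and acid closes the enol onto them), a catechol, and a triketone that is open to retro-Claisen cleavage whenever it is not enolised. The hard bond is C1–C2, which must be made at a carbon that already bears geranyl and sits beside C8. The strategy reads C2 and C3 as the two carbons of an alkyne conjugated to the C4 ketone and hung on C5, and C1 as the α-carbon of the C9 ketone in silyl enol ether form, so that a 6-endo-dig carbocyclisation forms C1–C2, closes ring A and sets C1 from C5.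

## Retrosynthetic reasoning

**32 ⇒ 31 ⇒ 30 ⇒ 25 + 29.** The enol is masked as its methyl ether and the catechol as a bis-silyl ether. The C3–aroyl bond is cut because, with both bridgeheads quaternary, C3–H of vinylogous ester 25 is the only acidic C–H. Forward, C3 must be metalated and acylated by 29. Adding the aryl ketone last keeps the catechol out of the gold and oxidation chemistry.

**25 ⇒ 24 ⇒ 23 ⇒ 22 ⇒ 21.** The C2 oxygen is removed, leading back to enone 21. Forward, C2 must be oxidised in the presence of five electron-rich alkenes. A nucleophilic epoxidation touches only the electron-poor C2=C3 bond; reductive cleavage of the C3–O bond and oxidation then give trione 24.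

**21 ⇒ 20.** The C1–C2 bond is cut. This is the most congested bond of the core, and cutting it turns ring A into a propynoyl group on C5 and a C9 enol ether, both accessible from a cyclohexanone. Forward, the enol ether carbon C1 must attack the terminal alkyne carbon in the 6-endo mode, and the axial acyl arm fixes C1.

**20 ⇒ 19 ⇒ 18 ⇒ 16.** The ynone comes from the propargylic alcohol. The enol ether and one methyl on C8 are traced to a conjugate methyl addition to tetrasubstituted enone 16: cutting C8–CH3 gives a precursor whose conjugate addition generates exactly the C9=C1 enolate. Deprotonation could not give this enol ether cleanly, since the only α-hydrogen would sit on a tertiary carbon beside CMe2.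

**16 ⇒ 13 + 14, 13 ⇒ 12 + 10.** The two C5 bonds are cut in a fixed order. The second electrophile enters anti to the C7 prenyl group, so the acyl arm (from ynal 14) must come second and the geranyl group (from 10) first. Both steps use the kinetic α′-enolate of the enone, the only enolate that does not endanger C7.

**12 ⇒ 11 ⇒ 9 + 10, 9 ⇒ 8 ⇒ 7.** The C1–geranyl bond is cut at the enone α-carbon. Forward this needs a vinyl carbanion, made by α-iodination, ketal protection and halogen–lithium exchange. Enolate-based α-alkylation of the enone would pass through the extended enolate and scramble C7.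

**7 ⇒ 6 ⇒ 5 ⇒ 3 + 4, 3 ⇒ 2 ⇒ 1.** Ring B is opened at C1=C8 (metathesis) and C5–C6 (alkylation). Lavandulol 2 then supplies C6, C7, C8, one C8 methyl and the prenyl group with the C7 configuration in place. Ketophosphonate 4 supplies C5, C9 and C1.

**29 ⇒ 28 ⇒ 26.** The aroyl chloride comes from protected protocatechuic acid.

## Alternatives that were turned down

**Alternative 1:** Ring B is cut at C5–C6 and C7–C8, a [4+2] between silyloxydiene A2 (C1, C9, C5, C8) and acrylimide A3 (C6, C7 and the future prenyl CH2). Forward, Cu(OTf)2 with a chiral bis(oxazoline) ligand (divalent copper) chelates A3 and A2 adds to give A1, with C7 set by the catalyst.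
- For: C7 is set catalytically with no resolution, the gem-dimethyl group needs no cuprate, and C9 emerges as a silyl enol ether pointing to C1. On these three points it is stronger than the chosen route, which discards half of racemic 1 and needs a conjugate addition to a tetrasubstituted enone.
- Against: A2 has a cis methyl on its terminus, so its s-cis conformer is strained and it is a poor diene. The C7–C8 bond joins a quaternary to a tertiary carbon. The Lewis acid can divert the silyl dienol ether to an open-chain Mukaiyama–Michael adduct or hydrolyse it. The imide of A1 needs about three further steps to become a prenyl group, and C1 is still C–H.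
- Comparison: the step count to a ring-B ketone is about the same. The chosen route offers ring-B bonds made by SN2, olefination and metathesis of predictable outcome, and a prenyl group present from the first compound.

**Alternative 2:** Both bridgehead–geranyl bonds are cut at the end. Forward, NiBr2(dme) (divalent nickel precatalyst) with 2,2′-bipyridine and zinc or a cathode reduces bis(N-acyloxyphthalimide) A5; loss of CO2 gives bridgehead radicals that are coupled with carbonate A6 to give A4.
- For: it is the most convergent plan. A4 is identical with 25, three steps from the target, and the core is built without side-chain alkenes, so ring construction and C2 oxidation face no competing olefins. On convergence and late-stage flexibility it is stronger.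
- Against: two quaternary C–C bonds must form in one pot from pyramidal bridgehead radicals that cannot delocalise into the flanking carbonyls, one of them beside CMe2. The allylnickel partner can deliver its tertiary terminus or lose the E-geometry by syn/anti exchange, and each leak is multiplied over two sites. Hydrogen capture gives bridgehead C–H. This substrate class has no precedent for the coupling, and A5 needs its own synthesis.
- Comparison: the chosen strategy offers geranyl groups introduced by SN2 reactions of carbanions with 10, which keep the olefin geometry, and quaternary centres made by an aldol reaction and by the ring closure.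

**Alternative 3:** The C1–C8 bond is cut; ring B is closed by attack of an enol ether on a tertiary C8 cation. Forward, Co(salen) (divalent cobalt) with PhSiH3 and an oxidant (anode or an N-fluoro-2,4,6-trimethylpyridinium salt) transfers a hydrogen atom to the isopropenyl CH2 of dienol ether A8. The radical is oxidised to the cation and one of the two enol ether carbons attacks to give A7.
- For: the lavandulyl unit delivers C6, C7, C8, both C8 methyls and the prenyl group with no metathesis and no cuprate. A8 is symmetric and quickly assembled, and C5 is set by desymmetrisation. In steps to the bicycle it is clearly stronger.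
- Against: A8 holds three other trisubstituted alkenes and two enol ethers that compete for the hydrogen atom and for the cation. The choice between the two enol ether termini, which fixes C5 relative to C7, rests on a modest conformational bias. A7 still lacks the two hardest features: C1 is C–H beside C8 and C2 is CH2, so bridgehead geranylation next to CMe2 and a C2 oxidation remain.
- Comparison: the chosen strategy forms the C1 quaternary centre in the ring closure with geranyl already in place, and leaves only an oxidation of C2 from an enone.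

Key step: step 14

Remarks on assumptions:
- Candida antarctica lipase B is taken to acetylate (R)-lavandulol faster; if the preference is the opposite, the (S)-alcohol is obtained from the ester fraction by methanolysis.
- O-Methylation of 24 is drawn at the less hindered C4 oxygen; the C2-O-methyl isomer would pass through steps 21–23 in the same way to the same target.
- Locants of the bicyclic compounds follow the C1–C9 scheme of the analysis; centres that are destroyed later (C6 of 13, the carbinol carbon of 15–19) are carried as mixtures.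

## Route

Step 1
Reactants: 1 (±)-lavandulol
Product: 2 (S)-lavandulol [(2S)-5-methyl-2-(prop-1-en-2-yl)hex-4-en-1-ol]
Conditions: immobilised Candida antarctica lipase B, vinyl acetate, hexane, rt, stopped beyond half conversion; chromatography
Reagents that add atoms: none
Why: Lipase-catalysed kinetic resolution by enantioselective transesterification: the (R)-alcohol is expected to be acetylated faster, so the (S)-alcohol remains and is enriched by running past half conversion. No bond at the stereocentre is touched.

Step 2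
Reactants: 2 (S)-lavandulol
Product: 3 (S)-lavandulyl iodide [(3S)-3-(iodomethyl)-2,6-dimethylhepta-1,5-diene]
Conditions: PPh3, I2, imidazole, CH2Cl2, 0 °C → rt
Reagents that add atoms: iodine, II
Why: Appel-type iodination of a primary alcohol through the alkoxyphosphonium salt (SN2 at CH2); the stereocentre is one carbon away and is kept.

Step 3
Reactants: 4 dimethyl (2-oxopropyl)phosphonate; 3 (S)-lavandulyl iodide
Product: 5 dimethyl [(5S)-6-methyl-5-(3-methylbut-2-en-1-yl)-2-oxohept-6-en-1-yl]phosphonate
Conditions: 4, NaH, THF, 0 °C; n-BuLi, 0 °C; then 3, 0 °C → rt; aq. NH4Cl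
Reagents that add atoms: none
Why: γ-Alkylation of a β-ketophosphonate dianion: the terminal, more basic carbanion displaces the primary iodide by SN2 and forms C5–C6, while 4 brings C5, C9 and C1. The remaining stabilised monoanion does not react further.

Step 4
Reactants: 5 dimethyl [(5S)-6-methyl-5-(3-methylbut-2-en-1-yl)-2-oxohept-6-en-1-yl]phosphonate
Product: 6 (6S)-7-methyl-6-(3-methylbut-2-en-1-yl)octa-1,7-dien-3-one
Conditions: aq. HCHO (37%), K2CO3, THF/H2O, rt; used crude
Reagents that add atoms: formaldehyde, C=O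
Why: Horner–Wadsworth–Emmons methylenation with formaldehyde under carbonate conditions gives the vinyl ketone; the phosphonate carbon becomes C1. The enone is used at once to avoid oligomerisation.

Step 5
Reactants: 6 (6S)-7-methyl-6-(3-methylbut-2-en-1-yl)octa-1,7-dien-3-one
Product: 7 (4S)-3-methyl-4-(3-methylbut-2-en-1-yl)cyclohex-2-en-1-one
Conditions: second-generation Grubbs catalyst RuCl2(=CHPh)(PCy3)(H2IMes) (5 mol %), CH2Cl2 (0.01 M), 40 °C
Reagents that add atoms: none
Why: Ring-closing metathesis between the vinyl ketone and the isopropenyl group forms C1=C8 and the six-membered ring with loss of ethene; this closure should be faster than any engagement of the trisubstituted prenyl alkene. C7 is untouched.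

Step 6
Reactants: 7 (4S)-3-methyl-4-(3-methylbut-2-en-1-yl)cyclohex-2-en-1-one
Product: 8 (4S)-2-iodo-3-methyl-4-prenylcyclohex-2-en-1-one
Conditions: I2, pyridine/CH2Cl2, 0 °C → rt
Reagents that add atoms: iodine, II
Why: α-Iodination of the enone by pyridine addition, iodination of the enolate and elimination (Baylis–Hillman-type pathway); it acts only on the electron-poor alkene and involves no γ-deprotonation, so the prenyl group and C7 are safe.

Step 7
Reactants: 8 (4S)-2-iodo-3-methyl-4-prenylcyclohex-2-en-1-one
Product: 9 (8S)-6-iodo-7-methyl-8-prenyl-1,4-dioxaspiro[4.5]dec-6-ene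
Conditions: Me3SiOCH2CH2OSiMe3, Me3SiOTf (cat.), CH2Cl2, −78 → −20 °C; pyridine quench
Reagents that add atoms: 1,2-bis(trimethylsilyloxy)ethane, C[Si](C)(C)OCCO[Si](C)(C)C
Why: Silyl-transfer ketalisation under kinetic low-temperature conditions, which avoids the dienol pathway that could move the double bond toward C7; the ketal masks C9 for the organolithium step.

Step 8
Reactants: 9 (8S)-6-iodo-7-methyl-8-prenyl-1,4-dioxaspiro[4.5]dec-6-ene; 10 geranyl bromide
Product: 12 (4S)-2-geranyl-3-methyl-4-prenylcyclohex-2-en-1-one, via geranylated ketal 11 (not isolated)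
Conditions: t-BuLi (2.1 equiv), THF, −78 °C; 10, DMPU, −78 → 0 °C; then 10% aq. oxalic acid, THF, rt
Reagents that add atoms: water, O
Why: Iodine–lithium exchange gives an α-ketovinyl anion equivalent that is alkylated by SN2 at the primary allylic bromide with the E-geometry intact (C1–CH2 bond); mild aqueous acid then hydrolyses the allylic ketal. Alkylation at a vinylic carbanion leaves the γ-stereocentre C7 untouched.

Step 9
Reactants: 12 (4S)-2-geranyl-3-methyl-4-prenylcyclohex-2-en-1-one; 10 geranyl bromide
Product: 13 (4R)-2,6-digeranyl-3-methyl-4-prenylcyclohex-2-en-1-one (both C6 epimers)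
Conditions: LiN(i-Pr)2, THF, −78 °C; 10, −78 → −20 °C
Reagents that add atoms: none
Why: Kinetic α′-deprotonation gives the cross-conjugated enolate (C1 has no hydrogen and γ-deprotonation is slower at −78 °C), which is alkylated by SN2. The new centre (future C5) need not be controlled because it is enolised again in step 10.

Step 10
Reactants: 13 (4R)-2,6-digeranyl-3-methyl-4-prenylcyclohex-2-en-1-one; 14 3-(trimethylsilyl)propynal
Product: 16 (4R,6S)-2,6-digeranyl-3-methyl-4-prenyl-6-[3-(trimethylsilyl)-1-(trimethylsilyloxy)prop-2-yn-1-yl]cyclohex-2-en-1-one (carbinol epimers), via lithium aldolate 15 (not isolated)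
Conditions: LiN(i-Pr)2, THF, −78 °C; 14, −78 °C; then Me3SiCl, Et3N, −78 → 0 °C
Reagents that add atoms: chlorotrimethylsilane, C[Si](C)(C)Cl
Why: Aldol addition of the tetrasubstituted C5 enolate to the non-enolisable ynal forms C5–C4; allylic strain with the C8 methyl puts the C7 prenyl group pseudoaxial, so the aldehyde should enter C5 from the opposite face and the arm ends up trans to prenyl. Silylation of the aldolate in the same flask stops retro-aldol cleavage and protects the oxygen for step 11.

Step 11
Reactants: 16 (4R,6S)-2,6-digeranyl-3-methyl-4-prenyl-6-[3-(trimethylsilyl)-1-(trimethylsilyloxy)prop-2-yn-1-yl]cyclohex-2-en-1-one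
Product: 18 triisopropyl{[(4R,6S)-2,6-digeranyl-3,3-dimethyl-4-prenyl-6-[3-(trimethylsilyl)-1-(trimethylsilyloxy)prop-2-yn-1-yl]cyclohex-1-en-1-yl]oxy}silane (carbinol epimers), via lithium enolate 17 (not isolated)
Conditions: Me2CuLi (from MeLi and CuI, 3 equiv), Et2O, −30 → 0 °C; then i-Pr3SiOTf, Et3N, −78 → 0 °C
Reagents that add atoms: lithium dimethylcuprate, [Li+].C[Cu-]C; triisopropylsilyl trifluoromethanesulfonate, CC(C)[Si](C(C)C)(C(C)C)OS(=O)(=O)C(F)(F)F
Why: Conjugate addition of the methyl cuprate at C8 completes the gem-dimethyl group (no stereocentre) and gives the C9=C1 enolate regiospecifically, which O-silylation fixes as the tetrasubstituted enol ether; silyl ether and silylalkyne are inert to the cuprate. The triisopropylsilyl group is chosen over tert-butyldimethylsilyl because it should resist cleavage and 1,5 O-to-O migration in step 12.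

Step 12
Reactants: 18 triisopropylsilyl enol ether of step 11
Product: 19 1-[(1S,5R)-1,3-digeranyl-4,4-dimethyl-5-prenyl-2-(triisopropylsilyloxy)cyclohex-2-en-1-yl]prop-2-yn-1-ol (carbinol epimers)
Conditions: K2CO3, MeOH/THF, 0 °C → rt
Reagents that add atoms: none
Why: Base-catalysed methanolysis removes the trimethylsilyl groups from oxygen and from the alkyne carbon while the hindered triisopropylsilyl enol ether should survive. With C9 masked as an enol ether the free alkoxide cannot undergo retro-aldol cleavage.

Step 13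
Reactants: 19 1-[(1S,5R)-1,3-digeranyl-4,4-dimethyl-5-prenyl-2-(triisopropylsilyloxy)cyclohex-2-en-1-yl]prop-2-yn-1-ol
Product: 20 1-[(1R,5R)-1,3-digeranyl-4,4-dimethyl-5-prenyl-2-(triisopropylsilyloxy)cyclohex-2-en-1-yl]prop-2-yn-1-one
Conditions: Dess–Martin periodinane, NaHCO3, CH2Cl2, 0 °C; used at once
Reagents that add atoms: none
Why: Dess–Martin oxidation of the propargylic alcohol under buffered conditions gives the terminal ynone without touching the silyl enol ether or the alkenes.

Step 14
Reactants: 20 1-[(1R,5R)-1,3-digeranyl-4,4-dimethyl-5-prenyl-2-(triisopropylsilyloxy)cyclohex-2-en-1-yl]prop-2-yn-1-one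
Product: 21 (1S,5S,7R)-1,5-digeranyl-8,8-dimethyl-7-prenylbicyclo[3.3.1]non-2-ene-4,9-dione
Conditions: [(2-biphenylyl)(t-Bu)2PAu(NCMe)]SbF6 (5 mol %, monovalent gold), acetone with H2O (2 equiv), rt
Reagents that add atoms: none
Why: The cationic gold centre coordinates the terminal alkyne of the ynone, and C1 of the silyl enol ether attacks C2 anti to gold, giving a vinylgold at C3 and a silyloxocarbenium ion at C9. Water removes the silyl group and protodeauration at C3 releases the C2=C3 enone and the catalyst. The closest known reaction type is the gold-catalysed carbocyclisation of cyclic silyl enol ethers onto tethered alkynes, which gives bicyclo[3.3.1]nonenones. Ring A (C1–C2–C3–C4–C5–C9) closes in the 6-endo-dig mode. The new stereocentre C1 is controlled by C5: the acyl arm is axial on ring B and can reach C1 only from its own face, so C1–C2 forms cis to C5–C4, with the C7 prenyl group equatorial and the axial C8 methyl on the far face. 6-endo must beat 5-exo: the ynone is polarised so that the terminal carbon C2 is the electrophilic β-position, the 5-exo product would be a strained bicyclo[2.2.1]heptanone, and the bulky biarylphosphine favours the endo path. The enol ether must also beat the C5-geranyl alkene, which forms a 1,6-enyne with the ynone; the enol ether is by far the stronger π-nucleophile and is held next to C2 by the axial arm. Bond formation at the tetrasubstituted C1 beside C8 is the demanding element and is helped by the axial, staggered approach.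

Step 15
Reactants: 21 (1S,5S,7R)-1,5-digeranyl-8,8-dimethyl-7-prenylbicyclo[3.3.1]non-2-ene-4,9-dione
Product: 22 (1R,2R,3R,5R,7R)-2,3-epoxy-1,5-digeranyl-8,8-dimethyl-7-prenylbicyclo[3.3.1]nonane-4,9-dione (epoxide on the face syn to C9)
Conditions: t-BuOOH (in decane), DBU, CH2Cl2, 0 °C → rt
Reagents that add atoms: tert-butyl hydroperoxide, CC(C)(C)OO
Why: Weitz–Scheffer nucleophilic epoxidation: the peroxide anion adds to C2 from the face syn to C9, away from ring B, and the enolate closes the epoxide; a nucleophilic oxidant leaves the five electron-rich alkenes alone. The two new centres are removed again in steps 16 and 17.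

Step 16
Reactants: 22 (1R,2R,3R,5R,7R)-2,3-epoxy-1,5-digeranyl-8,8-dimethyl-7-prenylbicyclo[3.3.1]nonane-4,9-dione
Product: 23 (1R,2S,5S,7R)-1,5-digeranyl-2-hydroxy-8,8-dimethyl-7-prenylbicyclo[3.3.1]nonane-4,9-dione
Conditions: SmI2 (2.2 equiv, divalent samarium), THF/MeOH, −90 °C
Reagents that add atoms: none
Why: Single-electron reduction of the α,β-epoxy ketone: the ketyl expels the C3–O bond, and a second electron and a proton give the β-hydroxy ketone. At −90 °C the isolated C9 ketone and the alkenes should not be reduced.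

Step 17
Reactants: 23 (1R,2S,5S,7R)-1,5-digeranyl-2-hydroxy-8,8-dimethyl-7-prenylbicyclo[3.3.1]nonane-4,9-dione
Product: 24 (1R,5S,7R)-1,5-digeranyl-8,8-dimethyl-7-prenylbicyclo[3.3.1]nonane-2,4,9-trione (enolised across C2–C4)
Conditions: Dess–Martin periodinane, NaHCO3, CH2Cl2, 0 °C → rt
Reagents that add atoms: none
Why: Dess–Martin oxidation of a β-hydroxy ketone to the β-diketone, which enolises at once; C3 stays CH2/CH.

Step 18
Reactants: 24 (1R,5S,7R)-1,5-digeranyl-8,8-dimethyl-7-prenylbicyclo[3.3.1]nonane-2,4,9-trione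
Product: 25 (1R,5S,7R)-1,5-digeranyl-4-methoxy-8,8-dimethyl-7-prenylbicyclo[3.3.1]non-3-ene-2,9-dione
Conditions: Me3SiCHN2, MeOH/toluene, 0 °C → rt
Reagents that add atoms: (trimethylsilyl)diazomethane, C[Si](C)(C)C=[N+]=[N-]
Why: O-Methylation of the acidic enol by the diazomethane equivalent gives the vinylogous ester needed for C3 metalation; without it the base in step 21 would only form the diketone enolate.

Step 19
Reactants: 26 3,4-dihydroxybenzoic acid
Product: 28 3,4-bis(tert-butyldimethylsilyloxy)benzoic acid, via tris-silylated acid 27 (not isolated)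
Conditions: t-BuMe2SiCl (3.5 equiv), imidazole, DMF, rt; then AcOH/THF/H2O, rt
Reagents that add atoms: tert-butyldimethylsilyl chloride, CC(C)(C)[Si](C)(C)Cl
Why: Exhaustive silylation followed by selective hydrolysis of the silyl ester, which is far more labile than the aryl silyl ethers.

Step 20
Reactants: 28 3,4-bis(tert-butyldimethylsilyloxy)benzoic acid
Product: 29 3,4-bis(tert-butyldimethylsilyloxy)benzoyl chloride
Conditions: (COCl)2, DMF (cat.), CH2Cl2, 0 °C → rt; concentrated and used crude
Reagents that add atoms: oxalyl chloride, O=C(Cl)C(Cl)=O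
Why: Acid chloride formation through the chloroiminium (Vilsmeier) intermediate; the aryl silyl ethers tolerate the short exposure.

Step 21
Reactants: 25 (1R,5S,7R)-1,5-digeranyl-4-methoxy-8,8-dimethyl-7-prenylbicyclo[3.3.1]non-3-ene-2,9-dione; 29 3,4-bis(tert-butyldimethylsilyloxy)benzoyl chloride
Product: 30 (1S,5S,7R)-3-[3,4-bis(tert-butyldimethylsilyloxy)benzoyl]-1,5-digeranyl-4-methoxy-8,8-dimethyl-7-prenylbicyclo[3.3.1]non-3-ene-2,9-dione
Conditions: lithium 2,2,6,6-tetramethylpiperidide (from the amine and n-BuLi), THF, −78 °C; then 29, −78 → −40 °C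
Reagents that add atoms: none
Why: Vinylic deprotonation of the vinylogous ester at C3 by the hindered amide (the only acidic C–H, since both bridgeheads are quaternary), then C-acylation by the aroyl chloride. No stereocentre is affected.

Step 22
Reactants: 30 (1S,5S,7R)-3-[3,4-bis(tert-butyldimethylsilyloxy)benzoyl]-1,5-digeranyl-4-methoxy-8,8-dimethyl-7-prenylbicyclo[3.3.1]non-3-ene-2,9-dione
Product: 31 (1S,5S,7R)-3-(3,4-dihydroxybenzoyl)-1,5-digeranyl-4-methoxy-8,8-dimethyl-7-prenylbicyclo[3.3.1]non-3-ene-2,9-dione
Conditions: Et3N·3HF, THF, 0 °C → rt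
Reagents that add atoms: none
Why: Fluoride cleavage of the two aryl silyl ethers under buffered conditions; strong protic acid, which would close the enol oxygen onto the prenyl groups, is avoided.

Step 23
Reactants: 31 (1S,5S,7R)-3-(3,4-dihydroxybenzoyl)-1,5-digeranyl-4-methoxy-8,8-dimethyl-7-prenylbicyclo[3.3.1]non-3-ene-2,9-dione
Product: 32 (1S,5S,7R)-3-(3,4-dihydroxybenzoyl)-1,5-digeranyl-4-hydroxy-8,8-dimethyl-7-prenylbicyclo[3.3.1]non-3-ene-2,9-dione (CNP0178719.1)
Conditions: LiCl, degassed DMSO, 120 °C; then dilute aq. H3PO4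
Reagents that add atoms: none
Why: SN2 demethylation of the activated vinylogous ester by chloride gives the lithium enolate of the triketone, which is protonated on mild acidic work-up. The conditions are non-acidic and oxygen-free for the alkenes and the catechol.

## Compound list

1 | (±)-lavandulol | OCC(CC=C(C)C)C(C)=C | starting material
2 | (S)-lavandulol | OC[C@@H](CC=C(C)C)C(C)=C | intermediate
3 | (S)-lavandulyl iodide, (3S)-3-(iodomethyl)-2,6-dimethylhepta-1,5-diene | IC[C@@H](CC=C(C)C)C(C)=C | intermediate
4 | dimethyl (2-oxopropyl)phosphonate | CC(=O)CP(=O)(OC)OC | starting material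
5 | dimethyl [(5S)-6-methyl-5-(3-methylbut-2-en-1-yl)-2-oxohept-6-en-1-yl]phosphonate | COP(=O)(OC)CC(=O)CC[C@@H](CC=C(C)C)C(C)=C | intermediate
6 | (6S)-7-methyl-6-(3-methylbut-2-en-1-yl)octa-1,7-dien-3-one | C=CC(=O)CC[C@@H](CC=C(C)C)C(C)=C | intermediate
7 | (4S)-3-methyl-4-(3-methylbut-2-en-1-yl)cyclohex-2-en-1-one | O=C1CC[C@@H](CC=C(C)C)C(C)=C1 | intermediate
8 | (4S)-2-iodo-3-methyl-4-prenylcyclohex-2-en-1-one | O=C1CC[C@@H](CC=C(C)C)C(C)=C1I | intermediate
9 | (8S)-6-iodo-7-methyl-8-prenyl-1,4-dioxaspiro[4.5]dec-6-ene | C1COC2(O1)CC[C@@H](CC=C(C)C)C(C)=C2I | intermediate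
10 | geranyl bromide | BrC/C=C(\C)CCC=C(C)C | starting material
11 | (8S)-6-geranyl-7-methyl-8-prenyl-1,4-dioxaspiro[4.5]dec-6-ene | C1COC2(O1)CC[C@@H](CC=C(C)C)C(C)=C2C/C=C(\C)CCC=C(C)C | intermediate (not isolated)
12 | (4S)-2-geranyl-3-methyl-4-prenylcyclohex-2-en-1-one | O=C1CC[C@@H](CC=C(C)C)C(C)=C1C/C=C(\C)CCC=C(C)C | intermediate
13 | (4R)-2,6-digeranyl-3-methyl-4-prenylcyclohex-2-en-1-one, both C6 epimers | O=C1C(C/C=C(\C)CCC=C(C)C)C[C@@H](CC=C(C)C)C(C)=C1C/C=C(\C)CCC=C(C)C | intermediate
14 | 3-(trimethylsilyl)propynal | C[Si](C)(C)C#CC=O | starting material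
15 | lithium 1-[(1S,5R)-1,3-digeranyl-4-methyl-2-oxo-5-prenylcyclohex-3-en-1-yl]-3-(trimethylsilyl)prop-2-yn-1-olate, carbinol epimers | [Li+].[O-]C(C#C[Si](C)(C)C)[C@]1(C/C=C(\C)CCC=C(C)C)C[C@@H](CC=C(C)C)C(C)=C(C/C=C(\C)CCC=C(C)C)C1=O | intermediate (not isolated)
16 | (4R,6S)-2,6-digeranyl-3-methyl-4-prenyl-6-[3-(trimethylsilyl)-1-(trimethylsilyloxy)prop-2-yn-1-yl]cyclohex-2-en-1-one, carbinol epimers | C[Si](C)(C)C#CC(O[Si](C)(C)C)[C@]1(C/C=C(\C)CCC=C(C)C)C[C@@H](CC=C(C)C)C(C)=C(C/C=C(\C)CCC=C(C)C)C1=O | intermediate
17 | lithium (4R,6S)-2,6-digeranyl-3,3-dimethyl-4-prenyl-6-[3-(trimethylsilyl)-1-(trimethylsilyloxy)prop-2-yn-1-yl]cyclohex-1-en-1-olate | C[Si](C)(C)C#CC(O[Si](C)(C)C)[C@]1(C/C=C(\C)CCC=C(C)C)C[C@@H](CC=C(C)C)C(C)(C)C(C/C=C(\C)CCC=C(C)C)=C1[O-].[Li+] | intermediate (not isolated)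
18 | triisopropyl{[(4R,6S)-2,6-digeranyl-3,3-dimethyl-4-prenyl-6-[3-(trimethylsilyl)-1-(trimethylsilyloxy)prop-2-yn-1-yl]cyclohex-1-en-1-yl]oxy}silane | C[Si](C)(C)C#CC(O[Si](C)(C)C)[C@]1(C/C=C(\C)CCC=C(C)C)C[C@@H](CC=C(C)C)C(C)(C)C(C/C=C(\C)CCC=C(C)C)=C1O[Si](C(C)C)(C(C)C)C(C)C | intermediate
19 | 1-[(1S,5R)-1,3-digeranyl-4,4-dimethyl-5-prenyl-2-(triisopropylsilyloxy)cyclohex-2-en-1-yl]prop-2-yn-1-ol, carbinol epimers | C#CC(O)[C@]1(C/C=C(\C)CCC=C(C)C)C[C@@H](CC=C(C)C)C(C)(C)C(C/C=C(\C)CCC=C(C)C)=C1O[Si](C(C)C)(C(C)C)C(C)C | intermediate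
20 | 1-[(1R,5R)-1,3-digeranyl-4,4-dimethyl-5-prenyl-2-(triisopropylsilyloxy)cyclohex-2-en-1-yl]prop-2-yn-1-one | C#CC(=O)[C@]1(C/C=C(\C)CCC=C(C)C)C[C@@H](CC=C(C)C)C(C)(C)C(C/C=C(\C)CCC=C(C)C)=C1O[Si](C(C)C)(C(C)C)C(C)C | intermediate (key-step precursor)
21 | (1S,5S,7R)-1,5-digeranyl-8,8-dimethyl-7-prenylbicyclo[3.3.1]non-2-ene-4,9-dione | [C@]12(C/C=C(\C)CCC=C(C)C)C[C@@H](CC=C(C)C)C(C)(C)[C@](C/C=C(\C)CCC=C(C)C)(C=CC1=O)C2=O | intermediate (key-step product)
22 | (1R,2R,3R,5R,7R)-2,3-epoxy-1,5-digeranyl-8,8-dimethyl-7-prenylbicyclo[3.3.1]nonane-4,9-dione | [C@]12(C/C=C(\C)CCC=C(C)C)C[C@@H](CC=C(C)C)C(C)(C)[C@](C/C=C(\C)CCC=C(C)C)([C@H]3O[C@H]3C1=O)C2=O | intermediate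
23 | (1R,2S,5S,7R)-1,5-digeranyl-2-hydroxy-8,8-dimethyl-7-prenylbicyclo[3.3.1]nonane-4,9-dione | [C@]12(C/C=C(\C)CCC=C(C)C)C[C@@H](CC=C(C)C)C(C)(C)[C@](C/C=C(\C)CCC=C(C)C)([C@@H](O)CC1=O)C2=O | intermediate
24 | (1R,5S,7R)-1,5-digeranyl-8,8-dimethyl-7-prenylbicyclo[3.3.1]nonane-2,4,9-trione | [C@]12(C/C=C(\C)CCC=C(C)C)C[C@@H](CC=C(C)C)C(C)(C)[C@](C/C=C(\C)CCC=C(C)C)(C(=O)CC1=O)C2=O | intermediate
25 | (1R,5S,7R)-1,5-digeranyl-4-methoxy-8,8-dimethyl-7-prenylbicyclo[3.3.1]non-3-ene-2,9-dione | [C@]12(C/C=C(\C)CCC=C(C)C)C[C@@H](CC=C(C)C)C(C)(C)[C@](C/C=C(\C)CCC=C(C)C)(C(=O)C=C1OC)C2=O | intermediate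
26 | 3,4-dihydroxybenzoic acid | OC(=O)c1ccc(O)c(O)c1 | starting material
27 | tert-butyldimethylsilyl 3,4-bis(tert-butyldimethylsilyloxy)benzoate | CC(C)(C)[Si](C)(C)OC(=O)c1ccc(O[Si](C)(C)C(C)(C)C)c(O[Si](C)(C)C(C)(C)C)c1 | intermediate (not isolated)
28 | 3,4-bis(tert-butyldimethylsilyloxy)benzoic acid | OC(=O)c1ccc(O[Si](C)(C)C(C)(C)C)c(O[Si](C)(C)C(C)(C)C)c1 | intermediate
29 | 3,4-bis(tert-butyldimethylsilyloxy)benzoyl chloride | ClC(=O)c1ccc(O[Si](C)(C)C(C)(C)C)c(O[Si](C)(C)C(C)(C)C)c1 | intermediate
30 | (1S,5S,7R)-3-[3,4-bis(tert-butyldimethylsilyloxy)benzoyl]-1,5-digeranyl-4-methoxy-8,8-dimethyl-7-prenylbicyclo[3.3.1]non-3-ene-2,9-dione | [C@]12(C/C=C(\C)CCC=C(C)C)C[C@@H](CC=C(C)C)C(C)(C)[C@](C/C=C(\C)CCC=C(C)C)(C(=O)C(C(=O)c3ccc(O[Si](C)(C)C(C)(C)C)c(O[Si](C)(C)C(C)(C)C)c3)=C1OC)C2=O | intermediate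
31 | (1S,5S,7R)-3-(3,4-dihydroxybenzoyl)-1,5-digeranyl-4-methoxy-8,8-dimethyl-7-prenylbicyclo[3.3.1]non-3-ene-2,9-dione | [C@]12(C/C=C(\C)CCC=C(C)C)C[C@@H](CC=C(C)C)C(C)(C)[C@](C/C=C(\C)CCC=C(C)C)(C(=O)C(C(=O)c3ccc(O)c(O)c3)=C1OC)C2=O | intermediate
32 | (1S,5S,7R)-3-(3,4-dihydroxybenzoyl)-1,5-digeranyl-4-hydroxy-8,8-dimethyl-7-prenylbicyclo[3.3.1]non-3-ene-2,9-dione (CNP0178719.1) | CC(C)=CCC/C(C)=C/C[C@]12C[C@@H](CC=C(C)C)C(C)(C)[C@](C/C=C(\C)CCC=C(C)C)(C(=O)C(C(=O)c3ccc(O)c(O)c3)=C1O)C2=O | target

## Step count and least certain steps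

Total: 23 steps (21 in the main line, 2 for acid chloride 29). Longest linear sequence: 21 steps (1 → 32 through steps 1–18 and 21–23).

**Step 14 (key step).** The enol ether carbon is tetrasubstituted and sits beside C8, so C–C bond formation may be slower than protodesilylation of the enol ether by the wet medium, or than attack of the C5-geranyl alkene on the activated alkyne (1,6-enyne cycloisomerisation). Fallback: from 20 directly back to 21 by a Lewis-acid Mukaiyama–Michael closure. Me2AlCl in CH2Cl2 at −78 °C activates the ynone through its carbonyl oxygen instead of its π-bond, the silyl enol ether adds to C2, and the aluminium allenolate is protonated on work-up. No new isolated compound is made.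

**Step 11.** Conjugate addition to a tetrasubstituted enone flanked by two allyl-type chains may be slow, letting 1,2-addition or enolate proton exchange compete, and O-silylation of the congested enolate may be incomplete. Fallback: set out from 7, where the enone is only trisubstituted, and come back at 18.
- Me2CuLi addition to 7 with trapping of the enolate by 10 in DMPU should give 2-geranyl-3,3-dimethyl-4-prenylcyclohexanone F1.
- LiN(i-Pr)2 and 10 at the less hindered C5 give 2,6-digeranyl-3,3-dimethyl-4-prenylcyclohexanone F2.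
- LiN(i-Pr)2, 14 and Me3SiCl give the saturated aldol silyl ether F3.
- KN(SiMe3)2 and i-Pr3SiOTf remove the only remaining α-hydrogen (C1–H) and return to 18.
- The price is reliance on kinetic discrimination between C5–H and C1–H, and a less well-defined facial bias in the aldol step. Steps 6–9 and 11 are then not needed.

**Step 10.** Retro-aldol cleavage of the lithium aldolate before silylation and insufficient facial discrimination at C5 are the likely failures. Fallback: from 13 back to 16 through a Mukaiyama aldol reaction. LiN(i-Pr)2 and Me3SiCl convert 13 into 2-(trimethylsilyloxy)diene F4. BF3·OEt2 and 14 at −78 °C then give, irreversibly and through an open transition state that is more sensitive to the pseudoaxial prenyl group, hydroxy ketone F5. Me3SiCl and imidazole lead to 16.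

**Step 8.** Halogen–metal exchange between the vinyllithium and the allylic bromide (homocoupling, protonated ketal) or SN2′ attack can erode the alkylation. Fallback: from 8 directly back to 12 by a Stille coupling with geranyltributylstannane F6 (from 10 and Bu3SnLi), using Pd2(dba)3 (zerovalent palladium), AsPh3 and CuI in NMP. This omits step 7; its own weakness is partial allyl transposition.

**Step 15.** The peroxide anion may attack C4 or C9 of the non-enolisable 1,3-dicarbonyl unit and open the ring by retro-Claisen cleavage, or add too slowly at the neopentyl C2. Fallback: from 21 back to 23 by conjugate borylation. CuCl (monovalent copper), NaOt-Bu, Xantphos, B2pin2 and MeOH in THF should give the C2 pinacol boronate F7, and NaBO3·4H2O oxidises it to 23, so that 22 and the samarium step are bypassed.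

**Step 21.** Acylation of the hindered C3 carbanion may be sluggish, so that proton return or attack on a C9 ketone competes. Fallback: from 25 back to 30 in two steps. The same C3-lithium species is trapped with 3,4-bis(tert-butyldimethylsilyloxy)benzaldehyde F8 (from 3,4-dihydroxybenzaldehyde, t-BuMe2SiCl, imidazole), a smaller and more reactive electrophile, to give carbinol F9. Dess–Martin oxidation then leads to 30.

## Further compounds

F0 | step 14 | none | none
F1 | step 11 | (4S)-2-geranyl-3,3-dimethyl-4-prenylcyclohexanone (C2 epimers) | O=C1CC[C@@H](CC=C(C)C)C(C)(C)C1C/C=C(\C)CCC=C(C)C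
F2 | step 11 | (4R)-2,6-digeranyl-3,3-dimethyl-4-prenylcyclohexanone (C2 and C6 epimers) | O=C1C(C/C=C(\C)CCC=C(C)C)C[C@@H](CC=C(C)C)C(C)(C)C1C/C=C(\C)CCC=C(C)C
F3 | step 11 | (4R,6S)-2,6-digeranyl-3,3-dimethyl-4-prenyl-6-[3-(trimethylsilyl)-1-(trimethylsilyloxy)prop-2-yn-1-yl]cyclohexanone (C2 and carbinol epimers) | C[Si](C)(C)C#CC(O[Si](C)(C)C)[C@]1(C/C=C(\C)CCC=C(C)C)C[C@@H](CC=C(C)C)C(C)(C)C(C/C=C(\C)CCC=C(C)C)C1=O
F4 | step 10 | {[(4R)-2,6-digeranyl-3-methyl-4-prenylcyclohexa-1,5-dien-1-yl]oxy}trimethylsilane | C[Si](C)(C)OC1=C(C/C=C(\C)CCC=C(C)C)C[C@@H](CC=C(C)C)C(C)=C1C/C=C(\C)CCC=C(C)C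
F5 | step 10 | (4R,6S)-2,6-digeranyl-6-[1-hydroxy-3-(trimethylsilyl)prop-2-yn-1-yl]-3-methyl-4-prenylcyclohex-2-en-1-one (carbinol epimers) | C[Si](C)(C)C#CC(O)[C@]1(C/C=C(\C)CCC=C(C)C)C[C@@H](CC=C(C)C)C(C)=C(C/C=C(\C)CCC=C(C)C)C1=O
F6 | step 8 | geranyltributylstannane | CCCC[Sn](CCCC)(CCCC)C/C=C(\C)CCC=C(C)C
F7 | step 15 | (1S,5S,7R)-1,5-digeranyl-8,8-dimethyl-7-prenyl-2-(4,4,5,5-tetramethyl-1,3,2-dioxaborolan-2-yl)bicyclo[3.3.1]nonane-4,9-dione (C2 epimers) | [C@]12(C/C=C(\C)CCC=C(C)C)C[C@@H](CC=C(C)C)C(C)(C)[C@](C/C=C(\C)CCC=C(C)C)(C(B3OC(C)(C)C(C)(C)O3)CC1=O)C2=O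
F8 | step 21 | 3,4-bis(tert-butyldimethylsilyloxy)benzaldehyde | O=Cc1ccc(O[Si](C)(C)C(C)(C)C)c(O[Si](C)(C)C(C)(C)C)c1
F9 | step 21 | (1S,5S,7R)-3-{[3,4-bis(tert-butyldimethylsilyloxy)phenyl](hydroxy)methyl}-1,5-digeranyl-4-methoxy-8,8-dimethyl-7-prenylbicyclo[3.3.1]non-3-ene-2,9-dione (carbinol epimers) | [C@]12(C/C=C(\C)CCC=C(C)C)C[C@@H](CC=C(C)C)C(C)(C)[C@](C/C=C(\C)CCC=C(C)C)(C(=O)C(C(O)c3ccc(O[Si](C)(C)C(C)(C)C)c(O[Si](C)(C)C(C)(C)C)c3)=C1OC)C2=O
A1 | alternative 1 | 3-{[(1R)-2,2-dimethyl-4-(triisopropylsilyloxy)cyclohex-3-en-1-yl]carbonyl}-1,3-oxazolidin-2-one | O=C([C@@H]1CCC(O[Si](C(C)C)(C(C)C)C(C)C)=CC1(C)C)N1CCOC1=O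
A2 | alternative 1 | 4-methyl-2-(triisopropylsilyloxy)penta-1,3-diene | C=C(O[Si](C(C)C)(C(C)C)C(C)C)C=C(C)C
A3 | alternative 1 | 3-acryloyl-1,3-oxazolidin-2-one | C=CC(=O)N1CCOC1=O
A4 | alternative 2 | (1R,5S,7R)-1,5-digeranyl-4-methoxy-8,8-dimethyl-7-prenylbicyclo[3.3.1]non-3-ene-2,9-dione (identical with 25) | [C@]12(C/C=C(\C)CCC=C(C)C)C[C@@H](CC=C(C)C)C(C)(C)[C@](C/C=C(\C)CCC=C(C)C)(C(=O)C=C1OC)C2=O
A5 | alternative 2 | bis(1,3-dioxoisoindolin-2-yl) (7R)-4-methoxy-8,8-dimethyl-7-prenyl-2,9-dioxobicyclo[3.3.1]non-3-ene-1,5-dicarboxylate | [C@]12(C(=O)ON3C(=O)c4ccccc4C3=O)C[C@@H](CC=C(C)C)C(C)(C)[C@](C(=O)ON3C(=O)c4ccccc4C3=O)(C(=O)C=C1OC)C2=O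
A6 | alternative 2 | geranyl methyl carbonate | COC(=O)OC/C=C(\C)CCC=C(C)C
A7 | alternative 3 | 5-geranyl-4-methoxy-8,8-dimethyl-7-prenylbicyclo[3.3.1]non-3-en-9-one (C5 and C7 as in 21, C1–H, C2 methylene) | [C@]12(C/C=C(\C)CCC=C(C)C)C[C@@H](CC=C(C)C)C(C)(C)[C@H](CC=C1OC)C2=O
A8 | alternative 3 | 6-geranyl-6-[(R)-lavandulyl]-1,5-dimethoxycyclohexa-1,4-diene | COC1=CCC=C(OC)C1(C/C=C(\C)CCC=C(C)C)C[C@@H](CC=C(C)C)C(C)=C
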